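## Structural features

The target is a trans-2,3-diaryl-2,3-dihydrobenzofuran. Benzo ring A (C3a, C4 to C7, C7a) is fused to a dihydrofuran ring (O1, C2, C3). C2 carries a guaiacyl ring, C3 a resorcinyl ring, C4 a hydroxyl and C6 an (E)-4-hydroxy-3-methoxystyryl arm. The only stereocentres, C2 (R) and C3 (R), are adjacent and trans; C2 is a benzylic aryl ether carbon activated by a para oxygen, and C3 is doubly benzylic. The fragile parts are five free phenols, an electron-rich stilbene (light, acid, oxidants) and the ionisable C2–O1 bond. Two methyl ethers must survive, so the phenol protecting groups have to come off without a demethylating reagent. The real difficulty is the C3–C3a bond, which joins an aryl-bearing sp3 carbon to a ring A carbon hemmed in by the oxygens on C4 and C7a, together with absolute control at C2. Ring A has O1 on C7a, oxygen on C4 and carbon on C6, with C3a between two oxygens. That is the 5,7-dioxygenated ring of a 2-arylchroman-4-one once the carbonyl carbon is taken out of the ring. The plan therefore buys O1–C2 and ring A as a flavanone and makes C3–C3a by shifting the ring A carbon from the carbonyl carbon to C3; the excised carbon stays on C3 as a carboxyl handle for the resorcinyl ring.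

## Logic of the disconnections

26 to 25. The five O–CH2OCH3 bonds are cut. MOM acetals tolerate base, organometallics, light and palladium and leave with dilute acid that does not touch the two methyl ethers. All phenols are silenced in 25. The forward step needs acid mild enough not to ionise C2–O1 or protonate the stilbene.

25 to 20 and 22. The bond from C3 to the resorcinyl ipso carbon is cut. The carboxyl carbon left on C3 by the ring contraction can leave as CO2, so the whole resorcinyl ring is imported with its oxygens in place. Growing that ring from the carboxyl carbon by Claisen and aldol condensations was set aside: an ester with a C3–H next to an aryl ring would be deprotonated, not acylated, by a strongly basic carbon nucleophile, and a triketone would face retro-Claisen cleavage in hot alkali. The demand on the forward step is that the planar C3 radical be captured anti to the C2 aryl group (trans) and that the alkylnickel intermediate not eliminate towards the benzofuran.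

20 to 19 to 18. Only the O–N and O–CH3 bonds of the carboxyl derivative change. Saponification and carbodiimide activation are routine and keep C2 intact; C3 can stay or equilibrate to trans.

18 to 15 and 17. The bond from C6 to the vinyl carbon is cut. The stilbene must not be present during irradiation, and the C7 oxygen of the flavanone offers a triflate for free. 17 is one step from 16. The forward step must arylate an electron-rich styrene at the terminal carbon with E geometry.

15 to 12 (key step). C3–C3a is cut and C3a is re-attached to the carboxyl carbon, which becomes the ring carbonyl; C3 receives the diazo group. The problem shrinks to a flavanone with a phloroglucinol-derived ring A and one stereocentre. The structures on both sides of this step were checked atom by atom and need no correction. C2 is 2R in 10 and 15 but 2S in 12 and 13, only because C3 outranks the aryl group there. The forward step needs migration of the ring A carbon to beat hydrogen shift from C2. It also needs light that only the diazo ketone absorbs, and equilibration of C3 to trans.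

12 to 10. The C3=N2 bond is cut. A methylene activated by a single carbonyl does not accept a diazo group directly, and the enolate of 10 can open to the chalcone and lose C2. The design of 12 is therefore tightened in three ways. C3 is first trifluoroacetylated (11) through a short-lived enolate at −78 °C, and the diazo group is then transferred under amine base. 12 is irradiated at 365 nm or longer. The triflate is kept as a photochemically silent placeholder for the stilbene.

10 to 5 and 9. The bond from C2 to the guaiacyl ipso carbon is cut by an enantioselective conjugate arylation of the chromone, the only step that creates absolute configuration. It must deliver 2R (the mirror image of the common natural flavanones) and leave the triflate alone.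

5 to 4 to 3 to 1. The O5–MOM and O7–triflyl bonds and the one-carbon bridge O1–C2=C3 are cut. The chelated O5–H and the free, more acidic O7–H of 3 react in a fixed order, and 1 is symmetrical, so only one chromone can form.

9 to 7 to 6, 17 to 16 and 22 to 21. C–B and O–MOM bonds are cut back to three commercial phenols; the only demand is halogen–lithium exchange faster than ortho-lithiation.

## Other disconnections considered

Alternative 1: The cut removes three ring A bonds (C3a–C7a, C4–C5, C6–C7), so ring A is assembled from three alkynes. Two belong to the tethered diyne A2 (an ethynyl ether on O1 and a silyloxyalkyne on C3 of the preformed C2–C3 unit) and the third to the enyne A3. Cp*RuCl(cod) would join them in a [2+2+2] cyclotrimerisation to A1, closing the benzene ring and, through the O1–C2–C3 tether, the dihydrofuran ring in one operation.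
- In its favour: it is the most convergent construction. The styryl arm arrives with the third alkyne, so no late cross-coupling is needed. C4 emerges as a silyl ether distinct from the MOM ethers. The stereocentres sit on sp3 carbons that the metal does not touch. The usual preference of this catalyst for placing the substituent of a terminal alkyne meta to the substituted diyne terminus matches the 4-oxy, 6-styryl pattern.
- Against it here: A2 holds two ynol ethers. The ethynyl ether on a benzylic oxygen next to an electron-rich ring is prone to sigmatropic rearrangement and ketene formation on gentle warming, and the silyl ynol ether is hydrolytically delicate. A2 must also be made as one anti diastereomer and one enantiomer, a task as large as the whole front end of the chosen plan. The alkene of A3 offers the catalyst a second π-ligand.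
- Comparison: structurally it builds ring A de novo, where the chosen plan buys ring A and O1 from a phloroglucinol ketone. Mechanistically it needs chemo- and regiocontrol over three different alkynes, where the chosen key step needs one migration to beat one hydrogen shift. In step economy it is better after the key step (A1 is two deprotections from the target, against five operations in the chosen plan) and about equal in convergency. It is expected to be longer and less secure before the key step.

Alternative 2: The cut is O1–C2. A photoredox catalyst would reduce the N-acyloxyphthalimide A5, CO2 would leave, and the C2 radical would be oxidised to a cationic benzylic centre stabilised by the para oxygen of the guaiacyl ring. An ortho MOM ether oxygen of ring A would then close the ring and shed its MOM group, giving A4.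
- In its favour: C2 need not be carried through the synthesis, because it is created at ring closure under control of C3, with trans the expected kinetic and thermodynamic result. The ring A unit of A5 has two equivalent ortho MOM ethers, so there is no regiochemical question and no need to tell two phenols apart; this is better than the chosen plan, where O5 and O7 must be differentiated. A4 already holds all three aryl groups, so the endgame is a Heck coupling and deprotection, shorter than in the chosen plan. No base-labile chromanone enolate is involved.
- Against it here: the stereochemical burden moves to C3 of A5, a methine carrying two aryl rings, one of them 2,6-dioxygenated. Known catalysis serves this less well than aryl addition to a chromone. The cationic centre may lose the C3 proton (which would erase C3) or be taken by an external nucleophile. An ether oxygen is a weaker internal nucleophile than a free phenol. The aryl bromide must survive the reducing photocatalyst.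
- Comparison: it is equal on the use of a carboxyl group as a traceless handle, since the chosen plan also ends by expelling CO2 from an N-acyloxyphthalimide, though to make C3–aryl and not O1–C2. It is better on endgame length and ring A symmetry. It is weaker on the source of absolute configuration and on precedent for the ring-closing event. Overall step counts would be similar, with the risk concentrated in making A5.

Alternative 3: The cut is C5–C6 of ring A. Base would close the methyl carbon of the C4 acetyl group of the dihydrofuran diketone A7 onto the ketone carbon of its styryl ketone side chain. Loss of water and enolisation of the C4 carbonyl would give ring A as the free C4 phenol A6.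
- In its favour: it follows polyketide logic and needs no transition metal, no triflate and no cross-coupling. The stilbene comes in as an enone arm. The C4 hydroxyl is delivered free and already distinguished, which is better if C4 had to be addressed selectively and of no advantage here. Only MOM removal remains, the shortest endgame of all.
- Against it here: A7 is a vinylogous ester whose C3–H is vinylogously acidic, so base may epimerise C3 or open the ring by loss of O1. The methylene between the side-chain ketone and the enol ether carbon is more acidic than the acetyl methyl group, so the productive enolate is the minor one. The aryl vinyl ketone is a Michael acceptor for any enolate present. The trans-2,3-diaryl-dihydrofuran A7 has no enantioselective entry of the quality of the chromone arylation.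
- Comparison: the aromatising aldol is as dependable a reaction type as the ring contraction (equal), and the endgame is better. The chosen plan is stronger on where the absolute configuration comes from and on access to its key precursor. Overall length would depend on the route to A7.

Key step: step 8

Assumption: the (1R,4R)-diene is taken to deliver the aryl group to the chromone face that gives 2R, by analogy with its behaviour towards cyclic enones; if the sense proves opposite, the (1S,4S)-diene is used with no other change.

## Route

Step 1
Reactants: 1 2,4,6-trihydroxyacetophenone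
Product: 3 5,7-dihydroxy-4H-chromen-4-one, via enaminone 2 (not isolated)
Conditions: Me2NCH(OMe)2, DMF, 80 °C; then aq. HCl, 70 °C
Reagents that add atoms: N,N-dimethylformamide dimethyl acetal, COC(OC)N(C)C
Why: The amide acetal condenses with the acetyl methyl group to the enaminone; acid then promotes conjugate addition of an ortho hydroxyl and loss of dimethylamine (enaminone route to chromones), and the two ortho hydroxyls of 1 are equivalent, so one chromone results.

Step 2
Reactants: 3 5,7-dihydroxy-4H-chromen-4-one
Product: 4 5-hydroxy-4-oxo-4H-chromen-7-yl trifluoromethanesulfonate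
Conditions: PhNTf2 (1.05 equiv), Et3N, CH2Cl2/THF, 0 °C
Reagents that add atoms: N-phenylbis(trifluoromethanesulfonimide), O=S(=O)(N(c1ccccc1)S(=O)(=O)C(F)(F)F)C(F)(F)F
Why: O7–H is the more acidic phenol and is not held in the hydrogen bond to the C4 carbonyl that deactivates O5–H, so O-sulfonylation with the mild triflyl donor should go to O7 only.

Step 3
Reactants: 4 5-hydroxy-4-oxo-4H-chromen-7-yl trifluoromethanesulfonate
Product: 5 5-(methoxymethoxy)-4-oxo-4H-chromen-7-yl trifluoromethanesulfonate
Conditions: MOMCl, i-Pr2NEt, n-Bu4NI (cat.), CH2Cl2, 40 °C
Reagents that add atoms: chloromethyl methyl ether, COCCl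
Why: O-alkylation of the chelated phenol with the reactive α-chloro ether needs iodide catalysis and warming; the hindered amine does not attack the triflate or the chromone.

Step 4
Reactants: 6 4-bromo-2-methoxyphenol
Product: 7 4-bromo-2-methoxy-1-(methoxymethoxy)benzene
Conditions: MOMCl, i-Pr2NEt, CH2Cl2, 0 °C to rt
Reagents that add atoms: chloromethyl methyl ether, COCCl
Why: Plain O-alkylation of a phenol to its MOM acetal, which masks the acidic proton before lithiation.

Step 5
Reactants: 7 4-bromo-2-methoxy-1-(methoxymethoxy)benzene
Product: 9 [3-methoxy-4-(methoxymethoxy)phenyl]boronic acid, via aryllithium 8 (not isolated)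
Conditions: n-BuLi, THF, −78 °C; B(Oi-Pr)3, −78 °C to rt; aq. NH4Cl
Reagents that add atoms: triisopropyl borate, CC(C)OB(OC(C)C)OC(C)C; water, O
Why: Bromine–lithium exchange at −78 °C is faster than ortho-lithiation beside the MOM ether; the aryllithium is borylated and the borate hydrolysed under a mild quench that spares the acetal (lithiation–borylation).

Step 6
Reactants: 5 5-(methoxymethoxy)-4-oxo-4H-chromen-7-yl trifluoromethanesulfonate; 9 [3-methoxy-4-(methoxymethoxy)phenyl]boronic acid
Product: 10 (2R)-2-[3-methoxy-4-(methoxymethoxy)phenyl]-5-(methoxymethoxy)-4-oxo-3,4-dihydro-2H-chromen-7-yl trifluoromethanesulfonate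
Conditions: [RhCl(C2H4)2]2 (3 mol %), (1R,4R)-2,5-diphenylbicyclo[2.2.2]octa-2,5-diene (6.6 mol %), 9 (2 equiv), aq. K3PO4 (0.5 equiv), toluene/H2O, 40 °C
Reagents that add atoms: none
Why: Hayashi–Miyaura conjugate addition: the aryl group passes from boron to monovalent rhodium, adds to C2 of the chromone on the face chosen by the chiral diene (this sets C2 as R), and water protonates the rhodium enolate; the catalyst does not insert into the aryl triflate and the weak base spares it.

Step 7
Reactants: 10 (2R)-2-[3-methoxy-4-(methoxymethoxy)phenyl]-5-(methoxymethoxy)-4-oxo-3,4-dihydro-2H-chromen-7-yl trifluoromethanesulfonate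
Product: 12 (2S)-3-diazo-2-[3-methoxy-4-(methoxymethoxy)phenyl]-5-(methoxymethoxy)-4-oxo-3,4-dihydro-2H-chromen-7-yl trifluoromethanesulfonate, via trifluoroacetyl ketone 11 (not isolated)
Conditions: LiN(SiMe3)2, THF, −78 °C; CF3CO2CH2CF3, −78 °C, 10 min; aq. NH4Cl; then 4-acetamidobenzenesulfonyl azide, Et3N, H2O (1 equiv), MeCN, rt
Reagents that add atoms: 4-acetamidobenzenesulfonyl azide, CC(=O)Nc1ccc(cc1)S(=O)(=O)N=[N+]=[N-] (the N2 unit); 2,2,2-trifluoroethyl trifluoroacetate, O=C(OCC(F)(F)F)C(F)(F)F (trifluoroacetyl group of 11 only, absent from 12)
Why: Detrifluoroacetylative Regitz diazo transfer: the kinetic enolate is acylated within minutes at −78 °C, before it can open to the chalcone, and the 1,3-dicarbonyl 11 then takes the diazo group under amine base with loss of the trifluoroacetyl group; C2 is untouched and is S by name only.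

Step 8
Reactants: 12 (2S)-3-diazo-2-[3-methoxy-4-(methoxymethoxy)phenyl]-5-(methoxymethoxy)-4-oxo-3,4-dihydro-2H-chromen-7-yl trifluoromethanesulfonate
Product: 15 methyl (2R,3R)-2-[3-methoxy-4-(methoxymethoxy)phenyl]-4-(methoxymethoxy)-6-(trifluoromethanesulfonyloxy)-2,3-dihydro-1-benzofuran-3-carboxylate, via ketene 13 (not isolated), via cis ester 14 (not isolated)
Conditions: hν (365 nm LED), degassed MeOH/THF (4:1), 0.02 M, 15 °C; then DBU (0.2 equiv), 25 °C
Reagents that add atoms: methanol, CO
Why: Photochemical Wolff rearrangement with ring contraction: the cyclic diazo ketone 12 is fixed in the s-Z arrangement, so excitation expels N2 while the ring A carbon (C4a of the chromanone, C3a of the product) moves from the carbonyl carbon to C3, giving ketene 13, to which methanol adds. The closest known reaction type is the light-induced Wolff ring contraction of cyclic α-diazo ketones in an alcohol, 3-diazochroman-4-ones included, which gives dihydrobenzofuran-3-carboxylates. The dihydrofuran ring is not closed by a cyclisation; it arises by a 1,2-carbon shift that contracts the six-membered pyranone to the five-membered ring O1–C2–C3–C3a–C7a as C3–C3a forms. C3 is the new stereocentre: the ester enol from 13 can be protonated on either face, and whatever cis ester 14 results is equilibrated through the ester enolate by catalytic DBU to the trans ester 15, so the preset C2 centre controls C3 thermodynamically. The ring A carbon has to migrate faster than hydrogen shifts from C2 (flavone), faster than the guaiacyl ring shifts (isoflavone) and faster than O–H insertion into methanol; the s-Z geometry favours loss of N2 in concert with migration, and the migrating carbon is an electron-rich aryl carbon flanked by two oxygens. Light of 365 nm is absorbed by the diazo ketone alone, so the aryl triflate and the aryl ethers stay in their ground states. C2 carries no acidic hydrogen in 12 or 13, and opening of the ester enolate by loss of the O1 phenoxide would be the reverse of a 5-endo-trig closure, so C2 should be preserved.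

Step 9
Reactants: 16 4-vinylguaiacol (4-ethenyl-2-methoxyphenol)
Product: 17 4-ethenyl-2-methoxy-1-(methoxymethoxy)benzene
Conditions: MOMCl, i-Pr2NEt, CH2Cl2, 0 °C to rt (trace BHT)
Reagents that add atoms: chloromethyl methyl ether, COCCl
Why: O-alkylation of the phenol to the MOM acetal stops the vinylphenol from polymerising or oxidising in the coupling.

Step 10
Reactants: 15 methyl (2R,3R)-2-[3-methoxy-4-(methoxymethoxy)phenyl]-4-(methoxymethoxy)-6-(trifluoromethanesulfonyloxy)-2,3-dihydro-1-benzofuran-3-carboxylate; 17 4-ethenyl-2-methoxy-1-(methoxymethoxy)benzene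
Product: 18 methyl (2R,3R)-2-[3-methoxy-4-(methoxymethoxy)phenyl]-6-{(E)-2-[3-methoxy-4-(methoxymethoxy)phenyl]ethenyl}-4-(methoxymethoxy)-2,3-dihydro-1-benzofuran-3-carboxylate
Conditions: PdCl2(PPh3)2 (5 mol %), LiCl (3 equiv), Et3N, DMF, 90 °C, dark
Reagents that add atoms: none
Why: Mizoroki–Heck coupling of the unhindered C6 triflate; chloride keeps the arylpalladium neutral, which directs the aryl group to the terminal alkene carbon, and syn insertion then syn β-hydride elimination gives the E stilbene; amine and heat can only hold the C3 ester in its stable trans form.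

Step 11
Reactants: 18 methyl (2R,3R)-2-[3-methoxy-4-(methoxymethoxy)phenyl]-6-{(E)-2-[3-methoxy-4-(methoxymethoxy)phenyl]ethenyl}-4-(methoxymethoxy)-2,3-dihydro-1-benzofuran-3-carboxylate
Product: 19 (2R,3R)-2-[3-methoxy-4-(methoxymethoxy)phenyl]-6-{(E)-2-[3-methoxy-4-(methoxymethoxy)phenyl]ethenyl}-4-(methoxymethoxy)-2,3-dihydro-1-benzofuran-3-carboxylic acid
Conditions: LiOH, THF/MeOH/H2O, 40 °C; then cold 0.5 M HCl to pH 4
Reagents that add atoms: lithium hydroxide, [Li+].[OH-]
Why: Saponification of the methyl ester; MOM acetals, the stilbene and the aryl ether ring are stable to hydroxide, and brief cold acidification does not cleave the acetals.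

Step 12
Reactants: 19 (2R,3R)-2-[3-methoxy-4-(methoxymethoxy)phenyl]-6-{(E)-2-[3-methoxy-4-(methoxymethoxy)phenyl]ethenyl}-4-(methoxymethoxy)-2,3-dihydro-1-benzofuran-3-carboxylic acid
Product: 20 1,3-dioxoisoindolin-2-yl (2R,3R)-2-[3-methoxy-4-(methoxymethoxy)phenyl]-6-{(E)-2-[3-methoxy-4-(methoxymethoxy)phenyl]ethenyl}-4-(methoxymethoxy)-2,3-dihydro-1-benzofuran-3-carboxylate
Conditions: N-hydroxyphthalimide, i-PrN=C=Ni-Pr, DMAP (cat.), CH2Cl2, rt
Reagents that add atoms: N-hydroxyphthalimide, ON1C(=O)c2ccccc2C1=O
Why: Carbodiimide esterification gives the redox-active ester under neutral conditions; any epimerisation at C3 is immaterial because C3 becomes a radical in step 14.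

Step 13
Reactants: 21 5-bromobenzene-1,3-diol
Product: 22 1-bromo-3,5-bis(methoxymethoxy)benzene
Conditions: MOMCl (2.5 equiv), i-Pr2NEt, CH2Cl2, 0 °C to rt
Reagents that add atoms: chloromethyl methyl ether, COCCl
Why: Double O-alkylation of the two equivalent phenols gives the resorcinyl donor in the same protecting group as the rest of the molecule.

Step 14
Reactants: 20 1,3-dioxoisoindolin-2-yl (2R,3R)-2-[3-methoxy-4-(methoxymethoxy)phenyl]-6-{(E)-2-[3-methoxy-4-(methoxymethoxy)phenyl]ethenyl}-4-(methoxymethoxy)-2,3-dihydro-1-benzofuran-3-carboxylate; 22 1-bromo-3,5-bis(methoxymethoxy)benzene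
Product: 25 (2R,3R)-3-[3,5-bis(methoxymethoxy)phenyl]-2-[3-methoxy-4-(methoxymethoxy)phenyl]-6-{(E)-2-[3-methoxy-4-(methoxymethoxy)phenyl]ethenyl}-4-(methoxymethoxy)-2,3-dihydro-1-benzofuran, via aryllithium 23 (not isolated), via arylzinc chloride 24 (not isolated)
Conditions: 22 (3 equiv), n-BuLi, THF, −78 °C; ZnCl2, −78 °C to rt; then 20, NiCl2·glyme (20 mol %), 4,4′-di-tert-butyl-2,2′-bipyridine (40 mol %), THF/DMF, rt, dark
Reagents that add atoms: none
Why: Nickel-catalysed decarboxylative Negishi-type arylation of a redox-active ester: electron transfer from low-valent nickel fragments 20 into CO2, phthalimide anion and the benzylic C3 radical, which the aryl–nickel species captures on the face away from the C2 aryl group; reductive elimination then sets C3 as R, trans to C2, and the cis isomer, if any forms, is removed by chromatography at this stage.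

Step 15
Reactants: 25 (2R,3R)-3-[3,5-bis(methoxymethoxy)phenyl]-2-[3-methoxy-4-(methoxymethoxy)phenyl]-6-{(E)-2-[3-methoxy-4-(methoxymethoxy)phenyl]ethenyl}-4-(methoxymethoxy)-2,3-dihydro-1-benzofuran
Product: 26 5-[(2R,3R)-4-hydroxy-2-(4-hydroxy-3-methoxyphenyl)-6-[(E)-2-(4-hydroxy-3-methoxyphenyl)ethenyl]-2,3-dihydro-1-benzofuran-3-yl]benzene-1,3-diol
Conditions: 2 M HCl in MeOH/THF, 25 to 40 °C, argon, dark; NaHCO3 quench
Reagents that add atoms: none
Why: Acid-catalysed acetal exchange with methanol frees the five phenols and leaves the methyl ethers alone; the stilbene is remote from the resorcinyl ring, and any reversible ionisation of C2–O1 would reclose to the trans isomer under control of C3.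

## Compound list

1 | 2,4,6-trihydroxyacetophenone | CC(=O)c1c(O)cc(O)cc1O | starting material
2 | (E)-3-(dimethylamino)-1-(2,4,6-trihydroxyphenyl)prop-2-en-1-one | CN(C)/C=C/C(=O)c1c(O)cc(O)cc1O | intermediate (not isolated)
3 | 5,7-dihydroxy-4H-chromen-4-one | O=c1ccoc2cc(O)cc(O)c12 | intermediate
4 | 5-hydroxy-4-oxo-4H-chromen-7-yl trifluoromethanesulfonate | O=c1ccoc2cc(OS(=O)(=O)C(F)(F)F)cc(O)c12 | intermediate
5 | 5-(methoxymethoxy)-4-oxo-4H-chromen-7-yl trifluoromethanesulfonate | COCOc1cc(OS(=O)(=O)C(F)(F)F)cc2occc(=O)c12 | intermediate
6 | 4-bromo-2-methoxyphenol | COc1cc(Br)ccc1O | starting material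
7 | 4-bromo-2-methoxy-1-(methoxymethoxy)benzene | COCOc1ccc(Br)cc1OC | intermediate
8 | [3-methoxy-4-(methoxymethoxy)phenyl]lithium | [Li]c1ccc(OCOC)c(OC)c1 | intermediate (not isolated)
9 | [3-methoxy-4-(methoxymethoxy)phenyl]boronic acid | COCOc1ccc(B(O)O)cc1OC | intermediate
10 | (2R)-2-[3-methoxy-4-(methoxymethoxy)phenyl]-5-(methoxymethoxy)-4-oxo-3,4-dihydro-2H-chromen-7-yl trifluoromethanesulfonate | O=C1C[C@H](c2ccc(OCOC)c(OC)c2)Oc2cc(OS(=O)(=O)C(F)(F)F)cc(OCOC)c21 | intermediate
11 | (2R)-2-[3-methoxy-4-(methoxymethoxy)phenyl]-5-(methoxymethoxy)-4-oxo-3-(trifluoroacetyl)-3,4-dihydro-2H-chromen-7-yl trifluoromethanesulfonate (C3 not defined, largely enolised) | O=C1C(C(=O)C(F)(F)F)[C@H](c2ccc(OCOC)c(OC)c2)Oc2cc(OS(=O)(=O)C(F)(F)F)cc(OCOC)c21 | intermediate (not isolated)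
12 | (2S)-3-diazo-2-[3-methoxy-4-(methoxymethoxy)phenyl]-5-(methoxymethoxy)-4-oxo-3,4-dihydro-2H-chromen-7-yl trifluoromethanesulfonate | [N-]=[N+]=C1[C@H](c2ccc(OCOC)c(OC)c2)Oc2cc(OS(=O)(=O)C(F)(F)F)cc(OCOC)c2C1=O | intermediate (key precursor)
13 | (2S)-2-[3-methoxy-4-(methoxymethoxy)phenyl]-4-(methoxymethoxy)-3-(oxomethylidene)-2,3-dihydro-1-benzofuran-6-yl trifluoromethanesulfonate | O=C=C1[C@H](c2ccc(OCOC)c(OC)c2)Oc2cc(OS(=O)(=O)C(F)(F)F)cc(OCOC)c21 | intermediate (not isolated)
14 | methyl (2R,3S)-2-[3-methoxy-4-(methoxymethoxy)phenyl]-4-(methoxymethoxy)-6-(trifluoromethanesulfonyloxy)-2,3-dihydro-1-benzofuran-3-carboxylate (cis) | FC(F)(F)S(=O)(=O)Oc1cc(OCOC)c2c(c1)O[C@@H](c1ccc(OCOC)c(OC)c1)[C@H]2C(=O)OC | intermediate (not isolated)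
15 | methyl (2R,3R)-2-[3-methoxy-4-(methoxymethoxy)phenyl]-4-(methoxymethoxy)-6-(trifluoromethanesulfonyloxy)-2,3-dihydro-1-benzofuran-3-carboxylate (trans) | FC(F)(F)S(=O)(=O)Oc1cc(OCOC)c2c(c1)O[C@@H](c1ccc(OCOC)c(OC)c1)[C@@H]2C(=O)OC | intermediate (key product)
16 | 4-vinylguaiacol (4-ethenyl-2-methoxyphenol) | C=Cc1ccc(O)c(OC)c1 | starting material
17 | 4-ethenyl-2-methoxy-1-(methoxymethoxy)benzene | C=Cc1ccc(OCOC)c(OC)c1 | intermediate
18 | methyl (2R,3R)-2-[3-methoxy-4-(methoxymethoxy)phenyl]-6-{(E)-2-[3-methoxy-4-(methoxymethoxy)phenyl]ethenyl}-4-(methoxymethoxy)-2,3-dihydro-1-benzofuran-3-carboxylate | COCOc1ccc(/C=C/c2cc(OCOC)c3c(c2)O[C@@H](c2ccc(OCOC)c(OC)c2)[C@@H]3C(=O)OC)cc1OC | intermediate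
19 | (2R,3R)-2-[3-methoxy-4-(methoxymethoxy)phenyl]-6-{(E)-2-[3-methoxy-4-(methoxymethoxy)phenyl]ethenyl}-4-(methoxymethoxy)-2,3-dihydro-1-benzofuran-3-carboxylic acid | COCOc1ccc(/C=C/c2cc(OCOC)c3c(c2)O[C@@H](c2ccc(OCOC)c(OC)c2)[C@@H]3C(=O)O)cc1OC | intermediate
20 | 1,3-dioxoisoindolin-2-yl (2R,3R)-2-[3-methoxy-4-(methoxymethoxy)phenyl]-6-{(E)-2-[3-methoxy-4-(methoxymethoxy)phenyl]ethenyl}-4-(methoxymethoxy)-2,3-dihydro-1-benzofuran-3-carboxylate | COCOc1ccc(/C=C/c2cc(OCOC)c3c(c2)O[C@@H](c2ccc(OCOC)c(OC)c2)[C@@H]3C(=O)ON2C(=O)c4ccccc4C2=O)cc1OC | intermediate
21 | 5-bromobenzene-1,3-diol | Oc1cc(O)cc(Br)c1 | starting material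
22 | 1-bromo-3,5-bis(methoxymethoxy)benzene | COCOc1cc(Br)cc(OCOC)c1 | intermediate
23 | [3,5-bis(methoxymethoxy)phenyl]lithium | [Li]c1cc(OCOC)cc(OCOC)c1 | intermediate (not isolated)
24 | [3,5-bis(methoxymethoxy)phenyl]zinc chloride | Cl[Zn]c1cc(OCOC)cc(OCOC)c1 | intermediate (not isolated)
25 | (2R,3R)-3-[3,5-bis(methoxymethoxy)phenyl]-2-[3-methoxy-4-(methoxymethoxy)phenyl]-6-{(E)-2-[3-methoxy-4-(methoxymethoxy)phenyl]ethenyl}-4-(methoxymethoxy)-2,3-dihydro-1-benzofuran | COCOc1ccc(/C=C/c2cc(OCOC)c3c(c2)O[C@@H](c2ccc(OCOC)c(OC)c2)[C@@H]3c2cc(OCOC)cc(OCOC)c2)cc1OC | intermediate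
26 | 5-[(2R,3R)-4-hydroxy-2-(4-hydroxy-3-methoxyphenyl)-6-[(E)-2-(4-hydroxy-3-methoxyphenyl)ethenyl]-2,3-dihydro-1-benzofuran-3-yl]benzene-1,3-diol | COc1cc(/C=C/c2cc(O)c3c(c2)O[C@@H](c2ccc(O)c(OC)c2)[C@@H]3c2cc(O)cc(O)c2)ccc1O | target

## Step count and least certain steps

Total step count: 15. Longest linear sequence: 11 steps (steps 1, 2, 3, 6, 7, 8, 10, 11, 12, 14, 15).

Step 8 (key step). The likely failure is loss of N2 without concerted migration. Hydrogen would then shift from C2, which O1 and the guaiacyl ring activate, and the ring would aromatise to the flavone; insertion into the O–H bond of methanol could also compete. Absorption by the aryl triflate at shorter wavelength would add S–O cleavage. The fallback is the oxidative ring contraction of 10 by trivalent iodine (PhI(OAc)2 or PhI(OH)OTs in HC(OMe)3/MeOH with a trace of H2SO4, 0 °C). There the enol ether of 10 is iodinated at C3 and the same ring A carbon shifts from C4 to C3 as PhI leaves; the ortho ester collapses to the trans methyl ester. It sets out from 10 and returns at 15 and makes no compound outside the list (F0). Its own hazards are acid towards the MOM ethers and a competing shift of the guaiacyl ring.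

Step 7. The likely failure is opening of the lithium enolate of 10 to the chalcone phenoxide and reclosure, which erodes the C2 configuration, or incomplete trifluoroacetylation of a hindered enolate. The fallback avoids a metal enolate. 10 is condensed with t-BuOCH(NMe2)2 (toluene, 60 °C) to (2S,3E)-3-[(dimethylamino)methylidene] ketone F1. Diazo transfer to the enaminone with 4-acetamidobenzenesulfonyl azide (MeCN, rt) then splits off the N-sulfonylformamidine and returns to the route at 12.

Step 10. The likely failure is arylation at the internal alkene carbon through the cationic pathway that triflates open with electron-rich styrenes, together with E/Z erosion or polymerisation of 17. The fallback fixes the alkene geometry before the coupling. 17 is converted by cross-metathesis with vinylboronic acid pinacol ester (second-generation Grubbs catalyst, CH2Cl2, 40 °C) into (E)-styrylboronate F2. F2 is joined to 15 by Suzuki–Miyaura coupling (Pd(dppf)Cl2, K3PO4, dioxane/H2O, 70 °C), returning at 18.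

Step 14. The likely failures are poor facial selectivity in the capture of the planar C3 radical (a cis isomer cannot be corrected later), β-hydride elimination from the alkylnickel intermediate towards the aromatic benzofuran (loss of both stereocentres), and dimerisation or reduction of the radical. The fallback grows the resorcinyl ring from the ester carbon and keeps C3 under thermodynamic trans control. 18 is treated with excess dilithio-acetylacetone F3 (from acetylacetone and LiN(i-Pr)2, THF, −78 to 0 °C) in a Claisen-type acylation to triketone F4. Aqueous KOH (MeOH/H2O, argon, 25 to 50 °C) closes the terminal methyl carbon onto the ketone next to C3 and aromatises to resorcinol F5. MOM removal as in step 15 (HCl, MeOH/THF) returns to the route at 26. Its own weak points are deprotonation of 18 at C3 in place of acylation and retro-Claisen cleavage in alkali, which is why it is the fallback and not the main line.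

## Further compounds

F0 | step 8 | none | none
F1 | step 7 | (2S,3E)-3-[(dimethylamino)methylidene]-2-[3-methoxy-4-(methoxymethoxy)phenyl]-5-(methoxymethoxy)-4-oxo-3,4-dihydro-2H-chromen-7-yl trifluoromethanesulfonate | O=C1/C(=C/N(C)C)[C@H](c2ccc(OCOC)c(OC)c2)Oc2cc(OS(=O)(=O)C(F)(F)F)cc(OCOC)c21
F2 | step 10 | 2-{(E)-2-[3-methoxy-4-(methoxymethoxy)phenyl]ethenyl}-4,4,5,5-tetramethyl-1,3,2-dioxaborolane | COCOc1ccc(/C=C/B2OC(C)(C)C(C)(C)O2)cc1OC
F3 | step 14 | dilithium pentane-2,4-dione-1,3-diide | [Li+].[Li+].[CH2-]C(=O)[CH-]C(C)=O
F4 | step 14 | 1-[(2R,3R)-2-[3-methoxy-4-(methoxymethoxy)phenyl]-6-{(E)-2-[3-methoxy-4-(methoxymethoxy)phenyl]ethenyl}-4-(methoxymethoxy)-2,3-dihydro-1-benzofuran-3-yl]hexane-1,3,5-trione | COCOc1ccc(/C=C/c2cc(OCOC)c3c(c2)O[C@@H](c2ccc(OCOC)c(OC)c2)[C@@H]3C(=O)CC(=O)CC(C)=O)cc1OC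
F5 | step 14 | 5-[(2R,3R)-2-[3-methoxy-4-(methoxymethoxy)phenyl]-6-{(E)-2-[3-methoxy-4-(methoxymethoxy)phenyl]ethenyl}-4-(methoxymethoxy)-2,3-dihydro-1-benzofuran-3-yl]benzene-1,3-diol | COCOc1ccc(/C=C/c2cc(OCOC)c3c(c2)O[C@@H](c2ccc(OCOC)c(OC)c2)[C@@H]3c2cc(O)cc(O)c2)cc1OC
A1 | alternative 1 | (2R,3R) target skeleton with C4 triisopropylsilyl ether and four MOM ethers | COCOc1ccc(/C=C/c2cc(O[Si](C(C)C)(C(C)C)C(C)C)c3c(c2)O[C@@H](c2ccc(OCOC)c(OC)c2)[C@@H]3c2cc(OCOC)cc(OCOC)c2)cc1OC
A2 | alternative 1 | (R,R)-configured diyne: ethynyl ether of the benzylic alcohol with a triisopropylsilyloxy-ethynyl group on the neighbouring diaryl methine | C#CO[C@@H](c1ccc(OCOC)c(OC)c1)[C@@H](C#CO[Si](C(C)C)(C(C)C)C(C)C)c1cc(OCOC)cc(OCOC)c1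
A3 | alternative 1 | 4-[(E)-but-1-en-3-ynyl]-2-methoxy-1-(methoxymethoxy)benzene | C#C/C=C/c1ccc(OCOC)c(OC)c1
A4 | alternative 2 | (2R,3R)-6-bromo-3-[3,5-bis(methoxymethoxy)phenyl]-2-[3-methoxy-4-(methoxymethoxy)phenyl]-4-(methoxymethoxy)-2,3-dihydro-1-benzofuran | Brc1cc(OCOC)c2c(c1)O[C@@H](c1ccc(OCOC)c(OC)c1)[C@@H]2c1cc(OCOC)cc(OCOC)c1
A5 | alternative 2 | 1,3-dioxoisoindolin-2-yl (3R)-3-[4-bromo-2,6-bis(methoxymethoxy)phenyl]-3-[3,5-bis(methoxymethoxy)phenyl]-2-[3-methoxy-4-(methoxymethoxy)phenyl]propanoate (C2 not defined) | O=C(ON1C(=O)c2ccccc2C1=O)C(c1ccc(OCOC)c(OC)c1)[C@@H](c1c(OCOC)cc(Br)cc1OCOC)c1cc(OCOC)cc(OCOC)c1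
A6 | alternative 3 | (2R,3R) target with free C4 hydroxyl and four MOM ethers | COCOc1ccc(/C=C/c2cc(O)c3c(c2)O[C@@H](c2ccc(OCOC)c(OC)c2)[C@@H]3c2cc(OCOC)cc(OCOC)c2)cc1OC
A7 | alternative 3 | (E)-1-[(4R,5R)-3-acetyl-4-[3,5-bis(methoxymethoxy)phenyl]-5-[3-methoxy-4-(methoxymethoxy)phenyl]-4,5-dihydrofuran-2-yl]-4-[3-methoxy-4-(methoxymethoxy)phenyl]but-3-en-2-one | CC(=O)C1=C(CC(=O)/C=C/c2ccc(OCOC)c(OC)c2)O[C@@H](c2ccc(OCOC)c(OC)c2)[C@@H]1c1cc(OCOC)cc(OCOC)c1
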